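**Plan**

- Retrosynthetic cuts: the lactone C–O bond (back to a γ,δ-unsaturated acid), the cyclohexene C=C (ring-closing metathesis), and the ring CH2 next to the quaternary carbon (back to a ketone). Then, in one stroke, the bond from the quaternary lactone α-carbon to the ring-fusion CH together with the adjacent C–Br bond, which leads back to an alkenylcyclobutanol. Then the alkenyl–carbinol bond, the acetone aldol bond, the cyclobutanone ([2+2]) and the allyl–ring A bond.
- Forward ring order: ring A by bromonium cyclisation, cyclobutanone by ketene cycloaddition, cyclopentanone by ring expansion, cyclohexene by metathesis, lactone last.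
- Enabling feature: in the core cyclohexane the CHBr carbon sits directly on the quaternary carbon shared by the cyclopentane and the lactone, and its equatorial C–Br bond is antiperiplanar to the bond joining that quaternary carbon to the ring-fusion CH. This is the arrangement left when bromine and a migrating carbon add anti across an alkene.
- Stereochemistry: the ring A C–Br centre comes from a sulfoximine resolution and its carbinol from equatorial allyl addition. The two cyclobutane centres come from a chiral lithium amide and a trans aldol, and the cyclobutanol from addition anti to the α-arm. The quaternary and CHBr centres come from the ring expansion (retention in the migrating carbon, anti addition across the (E)-alkene). The lactone C–O centre is fixed by the bridged ring.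

Key step: step 15

Assumption: the route is written for whichever antipode of lithium bis(1-phenylethyl)amide removes the ring proton that leads to the configuration drawn for 21; both antipodes of the amine are sold.

**Step 1**
Reactants: 1 prenyl bromide; 2 methyl acetoacetate
Product: 4 methyl 7-methyl-3-oxooct-6-enoate, via acetoacetate dianion 3 (not isolated)
Conditions: NaH, THF, 0 °C; n-BuLi, 0 °C; then 1, 0 °C to rt; aq. HCl
Reagents that add atoms: none
Why: γ-Alkylation of the acetoacetate dianion, in which the more basic terminal carbanion displaces the allylic bromide (SN2) and the β-keto ester is regenerated on acidification.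

**Step 2**
Reactants: 4 methyl 7-methyl-3-oxooct-6-enoate
Product: 5 methyl 3-bromo-2,2-dimethyl-6-oxocyclohexane-1-carboxylate (racemic)
Conditions: Et2SBr·SbCl5Br (BDSB), MeNO2, −25 °C
Reagents that add atoms: bromodiethylsulfonium bromopentachloroantimonate, CC[S+](Br)CC.Cl[Sb-](Cl)(Cl)(Cl)(Cl)Br
Why: Bromonium-induced cation–olefin cyclisation terminated by the β-keto ester enol, whose carbon captures the tertiary end of the bromonium ion to close the six-membered ring; the product is racemic at C–Br and the ester-bearing centre disappears in step 3.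

**Step 3**
Reactants: 5 methyl 3-bromo-2,2-dimethyl-6-oxocyclohexane-1-carboxylate
Product: 6 4-bromo-3,3-dimethylcyclohexan-1-one (racemic)
Conditions: 48% aq. HBr, AcOH, 90 °C
Reagents that add atoms: none
Why: Acid-mediated ester hydrolysis and decarboxylation of the β-keto acid; the acidic medium keeps the ketone as enol rather than enolate so the γ-bromide is not displaced to a cyclopropane, and bromide as the only halide makes any exchange degenerate.

**Step 4**
Reactants: 6 4-bromo-3,3-dimethylcyclohexan-1-one (racemic); 7 (S)-N,S-dimethyl-S-phenylsulfoximine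
Product: 9 (1R,4S)-4-bromo-3,3-dimethyl-1-{[(S)-N-methyl-S-phenylsulfonimidoyl]methyl}cyclohexan-1-ol, via lithiated sulfoximine 8 (not isolated)
Conditions: n-BuLi, THF, 0 °C; then 6, −78 °C; H2O; separation of the two adducts on silica
Reagents that add atoms: none
Why: Resolution of a ketone through diastereomeric β-hydroxysulfoximines: the lithiated enantiopure sulfoximine should add to both antipodes from the equatorial side (the axial 3-methyl blocks axial approach), and the adduct of the (S)-ketone is kept after chromatographic separation, its configuration to be secured by X-ray diffraction.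

**Step 5**
Reactants: 9 the β-hydroxysulfoximine
Product: 10 (S)-4-bromo-3,3-dimethylcyclohexan-1-one
Conditions: xylene, 130 °C
Reagents that add atoms: none
Why: Thermal retro-addition of the β-hydroxysulfoximine releases the ketone and the sulfoximine under neutral conditions that do not touch the C–Br stereocentre.

**Step 6**
Reactants: 10 (S)-4-bromo-3,3-dimethylcyclohexan-1-one; 11 allylmagnesium bromide
Product: 12 (1S,4S)-1-allyl-4-bromo-3,3-dimethylcyclohexan-1-ol
Conditions: Et2O, −78 °C; H2O
Reagents that add atoms: none
Why: Grignard 1,2-addition in which the axial methyl at C3 blocks axial approach, so the allyl group should enter equatorially and the new hydroxyl end axial and cis to the equatorial bromine; the cis alkoxide cannot displace the bromide.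

**Step 7**
Reactants: 12 (1S,4S)-1-allyl-4-bromo-3,3-dimethylcyclohexan-1-ol
Product: 13 [(1S,4S)-1-allyl-4-bromo-3,3-dimethylcyclohexyl]oxy(tert-butyl)dimethylsilane
Conditions: TBSOTf, 2,6-lutidine, CH2Cl2, 0 °C to rt
Reagents that add atoms: tert-butyldimethylsilyl triflate, CC(C)(C)[Si](C)(C)OS(=O)(=O)C(F)(F)F
Why: Silyl triflate silylation of a tertiary alcohol; the ether shields the hydroxyl from dichloroketene and from the later dehydration.

**Step 8**
Reactants: 13 the allyl silyl ether; 14 trichloroacetyl chloride
Product: 16 2,2-dichloro-3-{[(1S,4S)-4-bromo-1-(tert-butyldimethylsilyloxy)-3,3-dimethylcyclohexyl]methyl}cyclobutan-1-one, via dichloroketene 15 (not isolated)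
Conditions: Zn(Cu), POCl3, Et2O, rt
Reagents that add atoms: none
Why: [2+2] cycloaddition of dichloroketene (from zinc dechlorination of the acid chloride) to the terminal alkene, the carbonyl carbon bonding to the terminal CH2; the mixture at the new ring carbon is of no consequence because that carbon stops being a stereocentre in step 9.

**Step 9**
Reactants: 16 the dichlorocyclobutanone
Product: 17 3-{[(1S,4S)-4-bromo-1-(tert-butyldimethylsilyloxy)-3,3-dimethylcyclohexyl]methyl}cyclobutan-1-one
Conditions: Zn, NH4Cl, MeOH, rt
Reagents that add atoms: none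
Why: Reductive dechlorination of the α,α-dichloro ketone through zinc enolates; an unactivated secondary bromide is inert to zinc dust at room temperature.

**Step 10**
Reactants: 17 the cyclobutanone; 18 acetone
Product: 21 (2R,3R)-3-{[(1S,4S)-4-bromo-1-(tert-butyldimethylsilyloxy)-3,3-dimethylcyclohexyl]methyl}-2-[2-(trimethylsilyloxy)propan-2-yl]cyclobutan-1-one, via lithium enolate 19 (not isolated), via lithium aldolate 20 (not isolated)
Conditions: C2-symmetric bis(1-phenylethyl)amine of the enantiomeric series that gives (2R,3R)-21, n-BuLi, LiCl, THF, −78 °C; 18, −78 °C; TMSCl, −78 to −20 °C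
Reagents that add atoms: chlorotrimethylsilane, C[Si](C)(C)Cl
Why: Enantioselective deprotonation by a chiral lithium amide desymmetrises the prochiral 3-substituted cyclobutanone, the enolate adds to acetone anti to the ring substituent (aldol addition, 2,3-trans) and cold silylation of the aldolate forestalls retro-aldol, so the amide fixes both new ring centres independently of ring A.

**Step 11**
Reactants: 22 propargyl alcohol; 23 allyl bromide
Product: 24 hex-5-en-2-yn-1-ol
Conditions: CuI (cat.), K2CO3, n-Bu4NCl, DMF, rt
Reagents that add atoms: none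
Why: Copper-catalysed allylation of a terminal alkyne (copper acetylide substitution of the allylic bromide) gives the skipped enyne.

**Step 12**
Reactants: 24 hex-5-en-2-yn-1-ol
Product: 25 (E)-2-(tributylstannyl)hexa-2,5-dien-1-ol
Conditions: Bu3SnH, PdCl2(PPh3)2 (cat.), THF, 0 °C to rt
Reagents that add atoms: tributyltin hydride, CCCC[SnH](CCCC)CCCC
Why: Palladium-catalysed syn-hydrostannation in which the propargylic hydroxyl steers tin to the proximal alkyne carbon and cis delivery of H and Sn fixes the geometry with tin trans to the allyl chain; any distal isomer is removed by chromatography.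

**Step 13**
Reactants: 25 (E)-2-(tributylstannyl)hexa-2,5-dien-1-ol
Product: 26 (E)-tert-butyldimethyl{[2-(tributylstannyl)hexa-2,5-dien-1-yl]oxy}silane
Conditions: TBSCl, imidazole, DMF, rt
Reagents that add atoms: tert-butyldimethylsilyl chloride, CC(C)(C)[Si](C)(C)Cl
Why: Standard silylation of a primary alcohol under conditions that do not protodestannylate the alkenylstannane.

**Step 14**
Reactants: 21 the silyloxypropyl cyclobutanone; 26 the alkenylstannane
Product: 28 (E)-alkenylcyclobutanol (hydroxyl cis to the silyloxypropyl arm; alkenyl group cis to the ring A methylene arm), via alkenyllithium 27 (not isolated)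
Conditions: n-BuLi, THF, −78 °C; then 21, −78 °C; H2O
Reagents that add atoms: none
Why: Tin–lithium exchange with retention of alkene geometry and 1,2-addition to the strained ketone; the reagent should approach anti to the bulky α-(silyloxypropyl) group, which sets the carbinol centre with the hydroxyl cis to that arm.

**Step 15**
Reactants: 28 the (E)-alkenylcyclobutanol
Product: 29 α-quaternary β-bromo cyclopentanone (bromoallyl branch trans to the silyloxypropyl arm)
Conditions: NBS, propylene oxide, i-PrOH, −78 to −40 °C
Reagents that add atoms: N-bromosuccinimide, O=C1CCC(=O)N1Br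
Why: Halonium-induced semipinacol rearrangement: NBS forms a bromonium ion on the electron-rich trisubstituted alkene, and as its bond to the carbon next to the carbinol ionises the substituted ring carbon shifts to that carbon antiperiplanar to bromine while the hydroxyl becomes the ketone, relief of four-membered ring strain driving the shift. The closest known reaction type is the N-halosuccinimide ring expansion of 1-alkenylcyclobutanols to α-quaternary β-halo cyclopentanones. The cyclopentanone arises by ring expansion through a 1,2-shift and not by an end-on closure, and the migrating CH keeps its configuration. The bromomethine is set by the stereospecific anti addition of bromine and carbon across the (E)-alkene, and the quaternary centre by the alkene face offered to the migrating carbon: in the reactive rotamer the CH2OTBS group lies beside the carbinol oxygen and the bromine-bearing carbon beside the ring CH2, so the bulkier bromoalkyl branch should end trans to the silyloxypropyl arm. The step needs migration of the substituted ring carbon over the ring CH2 (its higher substitution), attack on the trisubstituted alkene and not the vinyl group (higher nucleophilicity and the hydroxyl push) and no ether formation by the arm oxygen (the arm is trans to the alkenyl group and cannot reach the bromonium ion), while propylene oxide removes HBr.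

**Step 16**
Reactants: 29 the bromo cyclopentanone
Product: 30 hydroxy ketone (free 2-hydroxypropan-2-yl arm)
Conditions: PPTS (cat.), MeOH, 0 °C
Reagents that add atoms: none
Why: Acid-catalysed methanolysis of the labile tertiary trimethylsilyl ether; the neopentylic primary and the tertiary TBS ethers cleave far more slowly.

**Step 17**
Reactants: 30 the hydroxy ketone
Product: 31 isopropenyl ketone
Conditions: Burgess reagent, toluene, 60 °C
Reagents that add atoms: none
Why: Burgess dehydration (syn elimination through the sulfamate ester) of the tertiary alcohol; six methyl hydrogens and the strain of a tetrasubstituted alkene beside the quaternary carbon should favour the isopropenyl isomer.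

**Step 18**
Reactants: 31 the isopropenyl ketone
Product: 32 trans-fused bicyclic ketone with the trisubstituted cyclohexene
Conditions: second-generation Grubbs catalyst RuCl2(=CHPh)(PCy3)(H2IMes) (cat.), toluene, 80 °C
Reagents that add atoms: none
Why: Ring-closing olefin metathesis between the isopropenyl and vinyl groups, with loss of ethene, closes the cyclohexene trans-fused to the five-membered ring.

**Step 19**
Reactants: 32 the bicyclic ketone
Product: 33 tosylhydrazone of 32
Conditions: TsNHNH2, EtOH/THF, 60 °C
Reagents that add atoms: tosylhydrazide, Cc1ccc(cc1)S(=O)(=O)NN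
Why: Condensation of the ketone with tosylhydrazide; with the six-membered ring closed the equatorial bromide offers no backside to the hydrazone nitrogen, so pyrazoline formation is not expected.

**Step 20**
Reactants: 33 the tosylhydrazone
Product: 35 deoxygenated bicycle (ring CH2 in place of C=O), via N-boryl tosylhydrazine 34 (not isolated)
Conditions: catecholborane, CHCl3, 0 °C; then NaOAc·3H2O, reflux
Reagents that add atoms: none
Why: Caglioti-type reduction: hydroboration of the C=N bond by catecholborane, then acetate-induced loss of sulfinate and of dinitrogen from the alkyldiazene gives the methylene under conditions that leave alkyl bromides and the ring alkene untouched.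

**Step 21**
Reactants: 35 the bis-silyl ether
Product: 36 diol (primary CH2OH on the quaternary carbon; tertiary ring A hydroxyl)
Conditions: 48% aq. HF, MeCN, rt
Reagents that add atoms: none
Why: Fluoride-mediated cleavage of both TBS ethers; aqueous HF is too weak an acid to protonate the alkene or ionise the tertiary alcohol.

**Step 22**
Reactants: 36 the diol
Product: 37 hydroxy aldehyde
Conditions: Dess–Martin periodinane, CH2Cl2, rt
Reagents that add atoms: none
Why: Dess–Martin oxidation of the neopentylic primary alcohol; the tertiary alcohol cannot be oxidised and the α-quaternary aldehyde cannot epimerise or eliminate.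

**Step 23**
Reactants: 37 the hydroxy aldehyde
Product: 38 γ,δ-unsaturated carboxylic acid
Conditions: NaClO2, NaH2PO4, 2-methyl-2-butene, t-BuOH/H2O, rt
Reagents that add atoms: sodium chlorite, [Na+].[O-]Cl=O
Why: Pinnick oxidation with 2-methyl-2-butene as hypochlorite scavenger to protect the ring alkene; the equatorial bromide is gauche to the axial carboxyl, so decarboxylative elimination has no antiperiplanar path.

**Step 24**
Reactants: 38 the unsaturated acid
Product: 39 CNP0282702.2
Conditions: Co(salen) (cat., divalent cobalt; salen = N,N′-bis(3,5-di-tert-butylsalicylidene)cyclohexane-1,2-diaminate), N-fluoro-2,4,6-trimethylpyridinium tetrafluoroborate, (Me2SiH)2O, PhCF3, rt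
Reagents that add atoms: none
Why: Cobalt hydride hydrogen-atom-transfer hydroacyloxylation (radical–polar crossover): Markovnikov hydrogen transfer to the trisubstituted alkene gives the tertiary radical, which is oxidised and captured by the axial carboxyl to close the γ-lactone; the C–O centre is dictated by the bridged ring because the carboxyl reaches only one face, and the neutral conditions spare the tertiary alcohol of ring A.

**Compound list**

1 | prenyl bromide (1-bromo-3-methylbut-2-ene) | CC(C)=CCBr | starting material
2 | methyl acetoacetate | COC(=O)CC(C)=O | starting material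
3 | sodium lithium dianion of methyl acetoacetate | [Na+].[Li+].COC([O-])=CC(=C)[O-] | intermediate
4 | methyl 7-methyl-3-oxooct-6-enoate | COC(=O)CC(=O)CCC=C(C)C | intermediate
5 | methyl 3-bromo-2,2-dimethyl-6-oxocyclohexane-1-carboxylate (racemic, both epimers at C1) | COC(=O)C1C(=O)CCC(Br)C1(C)C | intermediate
6 | 4-bromo-3,3-dimethylcyclohexan-1-one (racemic) | CC1(C)CC(=O)CCC1Br | intermediate
7 | (S)-N,S-dimethyl-S-phenylsulfoximine | C[S@@](=O)(=NC)c1ccccc1 | starting material
8 | lithiated (S)-sulfoximine | [Li]C[S@@](=O)(=NC)c1ccccc1 | intermediate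
9 | (1R,4S)-4-bromo-3,3-dimethyl-1-{[(S)-N-methyl-S-phenylsulfonimidoyl]methyl}cyclohexan-1-ol (hydroxyl cis to bromine) | CC1(C)C[C@@](O)(C[S@@](=O)(=NC)c2ccccc2)CC[C@@H]1Br | intermediate
10 | (S)-4-bromo-3,3-dimethylcyclohexan-1-one | CC1(C)CC(=O)CC[C@@H]1Br | intermediate
11 | allylmagnesium bromide | C=CC[Mg]Br | starting material
12 | (1S,4S)-1-allyl-4-bromo-3,3-dimethylcyclohexan-1-ol | CC1(C)C[C@@](O)(CC=C)CC[C@@H]1Br | intermediate
13 | TBS ether of 12 | CC1(C)C[C@@](O[Si](C)(C)C(C)(C)C)(CC=C)CC[C@@H]1Br | intermediate
14 | trichloroacetyl chloride | ClC(=O)C(Cl)(Cl)Cl | starting material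
15 | dichloroketene | ClC(Cl)=C=O | intermediate
16 | 2,2-dichloro-3-{[(1S,4S)-4-bromo-1-(tert-butyldimethylsilyloxy)-3,3-dimethylcyclohexyl]methyl}cyclobutan-1-one (both epimers at C3) | CC1(C)C[C@@](O[Si](C)(C)C(C)(C)C)(CC2CC(=O)C2(Cl)Cl)CC[C@@H]1Br | intermediate
17 | 3-{[(1S,4S)-4-bromo-1-(tert-butyldimethylsilyloxy)-3,3-dimethylcyclohexyl]methyl}cyclobutan-1-one | CC1(C)C[C@@](O[Si](C)(C)C(C)(C)C)(CC2CC(=O)C2)CC[C@@H]1Br | intermediate
18 | acetone | CC(C)=O | starting material
19 | lithium enolate of 17 (one enantiotopic methylene deprotonated) | CC1(C)C[C@@](O[Si](C)(C)C(C)(C)C)(C[C@@H]2CC(O[Li])=C2)CC[C@@H]1Br | intermediate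
20 | lithium aldolate (2,3-trans) | CC1(C)C[C@@](O[Si](C)(C)C(C)(C)C)(C[C@@H]2CC(=O)[C@H]2C(C)(C)O[Li])CC[C@@H]1Br | intermediate
21 | (2R,3R)-3-{[ring A]methyl}-2-[2-(trimethylsilyloxy)propan-2-yl]cyclobutan-1-one (2,3-trans) | CC1(C)C[C@@](O[Si](C)(C)C(C)(C)C)(C[C@@H]2CC(=O)[C@H]2C(C)(C)O[Si](C)(C)C)CC[C@@H]1Br | intermediate
22 | propargyl alcohol | C#CCO | starting material
23 | allyl bromide | C=CCBr | starting material
24 | hex-5-en-2-yn-1-ol | C=CCC#CCO | intermediate
25 | (E)-2-(tributylstannyl)hexa-2,5-dien-1-ol | CCCC[Sn](CCCC)(CCCC)/C(CO)=C/CC=C | intermediate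
26 | TBS ether of 25 | CCCC[Sn](CCCC)(CCCC)/C(CO[Si](C)(C)C(C)(C)C)=C/CC=C | intermediate
27 | alkenyllithium (lithium trans to the allyl chain) | [Li]/C(CO[Si](C)(C)C(C)(C)C)=C/CC=C | intermediate
28 | (E)-alkenylcyclobutanol: ring A as TBS ether, arm as TMS ether, CH2OTBS on the alkene; hydroxyl cis to the arm | CC1(C)C[C@@](O[Si](C)(C)C(C)(C)C)(C[C@@H]2C[C@](O)(/C(CO[Si](C)(C)C(C)(C)C)=C/CC=C)[C@H]2C(C)(C)O[Si](C)(C)C)CC[C@@H]1Br | intermediate
29 | α-quaternary β-bromo cyclopentanone: CH2OTBS cis and CHBr-allyl trans to the silyloxypropyl arm | CC1(C)C[C@@](O[Si](C)(C)C(C)(C)C)(C[C@@H]2CC(=O)[C@@]([C@@H](Br)CC=C)(CO[Si](C)(C)C(C)(C)C)[C@H]2C(C)(C)O[Si](C)(C)C)CC[C@@H]1Br | intermediate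
30 | hydroxy ketone (arm as free tertiary alcohol) | CC1(C)C[C@@](O[Si](C)(C)C(C)(C)C)(C[C@@H]2CC(=O)[C@@]([C@@H](Br)CC=C)(CO[Si](C)(C)C(C)(C)C)[C@H]2C(C)(C)O)CC[C@@H]1Br | intermediate
31 | isopropenyl ketone | CC1(C)C[C@@](O[Si](C)(C)C(C)(C)C)(C[C@@H]2CC(=O)[C@@]([C@@H](Br)CC=C)(CO[Si](C)(C)C(C)(C)C)[C@H]2C(C)=C)CC[C@@H]1Br | intermediate
32 | trans-fused bicyclic ketone with methyl-substituted cyclohexene | CC1(C)C[C@@](O[Si](C)(C)C(C)(C)C)(C[C@@H]2CC(=O)[C@]3(CO[Si](C)(C)C(C)(C)C)[C@@H](Br)CC=C(C)[C@@H]23)CC[C@@H]1Br | intermediate
33 | tosylhydrazone of 32 (C=N geometry not defined) | CC1(C)C[C@@](O[Si](C)(C)C(C)(C)C)(C[C@@H]2CC(=NNS(=O)(=O)c4ccc(C)cc4)[C@]3(CO[Si](C)(C)C(C)(C)C)[C@@H](Br)CC=C(C)[C@@H]23)CC[C@@H]1Br | intermediate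
34 | N-(1,3,2-benzodioxaborol-2-yl) tosylhydrazine (new CH–N centre not defined) | CC1(C)C[C@@](O[Si](C)(C)C(C)(C)C)(C[C@@H]2CC(N(B4Oc5ccccc5O4)NS(=O)(=O)c6ccc(C)cc6)[C@]3(CO[Si](C)(C)C(C)(C)C)[C@@H](Br)CC=C(C)[C@@H]23)CC[C@@H]1Br | intermediate
35 | deoxygenated bicycle, bis-TBS ether | CC1(C)C[C@@](O[Si](C)(C)C(C)(C)C)(C[C@@H]2CC[C@]3(CO[Si](C)(C)C(C)(C)C)[C@@H](Br)CC=C(C)[C@@H]23)CC[C@@H]1Br | intermediate
36 | diol | CC1(C)C[C@@](O)(C[C@@H]2CC[C@]3(CO)[C@@H](Br)CC=C(C)[C@@H]23)CC[C@@H]1Br | intermediate
37 | hydroxy aldehyde | CC1(C)C[C@@](O)(C[C@@H]2CC[C@]3(C=O)[C@@H](Br)CC=C(C)[C@@H]23)CC[C@@H]1Br | intermediate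
38 | γ,δ-unsaturated carboxylic acid | CC1(C)C[C@@](O)(C[C@@H]2CC[C@]3(C(=O)O)[C@@H](Br)CC=C(C)[C@@H]23)CC[C@@H]1Br | intermediate
39 | CNP0282702.2 (dibromo hydroxy γ-lactone) | CC1(C)C[C@@](O)(C[C@@H]2CC[C@]34C(=O)O[C@](C)(CC[C@@H]3Br)[C@@H]24)CC[C@@H]1Br | target

**Step count**

Total: 24 steps. Longest linear sequence: 21 steps (steps 1–10 and 14–24). The alkenyl fragment takes 3 steps (11–13).

**Steps most likely to fail**

Step 15. The process at risk is rotation about the carbinol–alkene bond, which could deliver the migrating carbon to both alkene faces and give poor facial selectivity at the quaternary carbon. The fallback ties the carbinol oxygen to the allylic oxygen so that the CH2O group is held beside the carbinol oxygen. Setting out from 21, the O,C-dilithio reagent made from stannyl alcohol 25 with two equivalents of n-BuLi should add as in step 14 to give the diol F1. tBu2Si(OTf)2 and 2,6-lutidine should close the six-membered cyclic silylene F2, in which only the desired face of the alkene can align with the substituted ring bond. NBS then triggers the same 1,2-shift with the silyl ether oxygen as the donor, and aqueous work-up should leave the ketone as its di-tert-butyl(hydroxy)silyl ether F3. HF·pyridine removes that group and the trimethylsilyl ether to give the keto diol F4. TBSCl and imidazole silylate only the primary hydroxyl, which returns to the route at 30.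

Step 10. The processes at risk are reversal of the lithium aldolate (retro-aldol) before silylation and weak discrimination between the two ring methylenes under external quench. The fallback separates enolate formation from C–C bond formation. Setting out from 17, the same chiral amide with TMSCl present during deprotonation (internal quench) should give the silyl enol ether F5. TiCl4-mediated Mukaiyama aldol addition to acetone at −78 °C should give the trans hydroxy ketone F6 irreversibly. TMSCl and imidazole then return to the route at 21.

Step 19. The process at risk is stalled condensation at the neopentylic carbonyl, or decomposition of the hydrazone by other paths. The fallback removes the oxygen through the enol triflate. Setting out from 32, KHMDS and PhNTf2 should give the enol triflate F7. Pd(OAc)2/PPh3 with Bu3N and HCO2H should reduce it to the cyclopentene F8. Diimide (from 2-nitrobenzenesulfonylhydrazide and Et3N) should saturate the disubstituted ring alkene in preference to the trisubstituted one, which returns to the route at 35.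

**Further compounds**

F1 | step 15 | diol from 21 and the dilithio reagent (free CH2OH on the alkene) | CC1(C)C[C@@](O[Si](C)(C)C(C)(C)C)(C[C@@H]2C[C@](O)(/C(CO)=C/CC=C)[C@H]2C(C)(C)O[Si](C)(C)C)CC[C@@H]1Br
F2 | step 15 | cyclic di-tert-butylsilylene of F1 | CC1(C)C[C@@](O[Si](C)(C)C(C)(C)C)(C[C@@H]2C[C@@]3(O[Si](C(C)(C)C)(C(C)(C)C)OC\C3=C/CC=C)[C@H]2C(C)(C)O[Si](C)(C)C)CC[C@@H]1Br
F3 | step 15 | bromo cyclopentanone as di-tert-butyl(hydroxy)silyl ether | CC1(C)C[C@@](O[Si](C)(C)C(C)(C)C)(C[C@@H]2CC(=O)[C@@]([C@@H](Br)CC=C)(CO[Si](O)(C(C)(C)C)C(C)(C)C)[C@H]2C(C)(C)O[Si](C)(C)C)CC[C@@H]1Br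
F4 | step 15 | keto diol | CC1(C)C[C@@](O[Si](C)(C)C(C)(C)C)(C[C@@H]2CC(=O)[C@@]([C@@H](Br)CC=C)(CO)[C@H]2C(C)(C)O)CC[C@@H]1Br
F5 | step 10 | trimethylsilyl enol ether of 17 | CC1(C)C[C@@](O[Si](C)(C)C(C)(C)C)(C[C@@H]2CC(O[Si](C)(C)C)=C2)CC[C@@H]1Br
F6 | step 10 | trans β-hydroxy cyclobutanone | CC1(C)C[C@@](O[Si](C)(C)C(C)(C)C)(C[C@@H]2CC(=O)[C@H]2C(C)(C)O)CC[C@@H]1Br
F7 | step 19 | enol triflate of 32 | CC1(C)C[C@@](O[Si](C)(C)C(C)(C)C)(C[C@@H]2C=C(OS(=O)(=O)C(F)(F)F)[C@]3(CO[Si](C)(C)C(C)(C)C)[C@@H](Br)CC=C(C)[C@@H]23)CC[C@@H]1Br
F8 | step 19 | cyclopentene–cyclohexene diene | CC1(C)C[C@@](O[Si](C)(C)C(C)(C)C)(C[C@@H]2C=C[C@]3(CO[Si](C)(C)C(C)(C)C)[C@@H](Br)CC=C(C)[C@@H]23)CC[C@@H]1Br
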